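**Retrosynthetic overview**
- Feature used: in the lactone (O1, C2, C3, C4, C5), C4 carries two CH2 arms, C5 bonded to O1 and the benzylic CH2 bonded to ring B. Both are taken from the two equivalent methylenes of an oxetane sitting on C2 of a tert-butyl β-keto ester.
- Late disconnections: the silyl ether on ring A, then the benzylic CH2–ring B bond (nickel-catalysed reductive coupling of a bromomethyl lactone with 4-bromoveratrole).
- Key disconnection: O1–C5, made by enantioselective acid-catalysed opening of the oxetane by the ester carbonyl oxygen with loss of isobutene. It fixes C4, and C3 follows as the trans epimer.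
- The β-keto ester comes from Claisen acylation of tert-butyl 2-(oxetan-3-yl)acetate (Wittig olefination of oxetan-3-one, then hydrogenation) with silylated methyl vanillate.
- Ring order: rings A and B and the oxetane are bought; the lactone is the only ring formed (step 5), and the oxetane is consumed in forming it.

Key step: step 5

Assumption on the chemistry: the acid of step 5 is taken as whichever enantiomer opens the methylene that leads to (4S)-10; the sense of induction cannot be derived with certainty from known oxetane openings.

Remark on descriptors: ring A is the 4-hydroxy-3-methoxyphenyl ring and ring B the 3,4-dimethoxyphenyl ring. C4 is S in 10 and R in 11, 13 and 14 only because the priority of its exocyclic arm changes; the spatial arrangement is the same throughout.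

**Route**

Step 1
Reactants: 1 methyl vanillate (methyl 4-hydroxy-3-methoxybenzoate)
Product: 2 methyl 4-[(tert-butyldimethylsilyl)oxy]-3-methoxybenzoate
Conditions: TBSCl, imidazole, DMF, rt
Reagents that add atoms: tert-butyldimethylsilyl chloride, CC(C)(C)[Si](C)(C)Cl
Why: Imidazole-promoted silylation of the phenol masks the acidic OH, which would otherwise quench the enolate and deactivate the ester in the Claisen condensation of step 4.

Step 2
Reactants: 3 oxetan-3-one, 4 tert-butyl (triphenylphosphoranylidene)acetate
Product: 5 tert-butyl 2-(oxetan-3-ylidene)acetate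
Conditions: CH2Cl2, 0 °C to rt
Reagents that add atoms: none
Why: Wittig olefination with a stabilised ylide; oxetan-3-one is a strained, unusually electrophilic ketone that should condense at room temperature without opening of the four-membered ring.

Step 3
Reactants: 5 tert-butyl 2-(oxetan-3-ylidene)acetate
Product: 6 tert-butyl 2-(oxetan-3-yl)acetate
Conditions: H2 (1 atm), 10% Pd/C, EtOAc, rt
Reagents that add atoms: none
Why: Heterogeneous catalytic hydrogenation of the electron-poor exocyclic alkene; the oxetane C–O bonds should not be hydrogenolysed under these neutral conditions and no stereocentre is formed.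

Step 4
Reactants: 6 tert-butyl 2-(oxetan-3-yl)acetate, 2 methyl 4-[(tert-butyldimethylsilyl)oxy]-3-methoxybenzoate
Product: 8 tert-butyl 3-{4-[(tert-butyldimethylsilyl)oxy]-3-methoxyphenyl}-2-(oxetan-3-yl)-3-oxopropanoate (racemic at C2), via lithium enolate 7 (not isolated)
Conditions: LiN(SiMe3)2 (2.3 equiv), THF, −78 °C; then 2, −78 to −20 °C; AcOH quench at −78 °C
Reagents that add atoms: none
Why: Crossed Claisen condensation in which enolate 7 adds to the non-enolisable ester 2 and the second equivalent of base drives the reaction by deprotonating the β-keto ester; the oxetane is inert to base, the cold acidic quench keeps the liberated methoxide from attacking the aryl silyl ether, and the new C2 centre is formed racemic and stays labile.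

Step 5
Reactants: 8 tert-butyl 3-{4-[(tert-butyldimethylsilyl)oxy]-3-methoxyphenyl}-2-(oxetan-3-yl)-3-oxopropanoate
Product: 10 (3S,4S)-3-{4-[(tert-butyldimethylsilyl)oxy]-3-methoxybenzoyl}-4-(hydroxymethyl)oxolan-2-one, via lactonium ion 9 (not isolated)
Conditions: 3,3'-bis(2,4,6-triisopropylphenyl)-1,1'-binaphthalene-2,2'-diyl hydrogen phosphate (10 mol%; enantiomer chosen for (4S)-10), dry toluene, 40 °C
Reagents that add atoms: none
Why: Proposed new method: the phosphoric acid hydrogen-bonds to the oxetane oxygen of 8, the carbonyl oxygen of the tert-butyl ester displaces that oxygen at one of the two ring methylenes in an SN2 opening driven by ring strain, and the lactonium ion 9, held as an ion pair by the chiral phosphate, sheds its tert-butyl group as isobutene, which returns the acid and makes formation of the O1–C5 bond irreversible. The closest known reactions are chiral phosphoric acid catalysed desymmetrising openings of 3-substituted oxetanes by tethered hydroxyl and other heteroatom nucleophiles and the lactonisation of tert-butyl esters onto acid-activated epoxides or halonium ions with loss of isobutene; a β-keto ester carbonyl has not served as the internal nucleophile in such a desymmetrisation. The lactone closes in the 5-exo-tet mode (ester oxygen, C2, C3, C4 and the attacked methylene, which becomes C5), and the arm that is not attacked is released as the hydroxymethyl group. C4 is set by the catalyst, which presents one of the two methylenes to the ester oxygen inside its 3,3'-diaryl pocket; because C2 of 8 is stereogenic but epimerises through the enol under the acid, both antipodes of 8 are drained through the matched arrangement, and C3 of 10, still acidic, settles trans to the C4 substituent under thermodynamic control. The step needs the ester oxygen to win over the aryl ketone oxygen and over the enol; the substrate answers this only through its tert-butyl ester, the one oxygen donor whose onium ion can discharge by simple loss of isobutene, so this chemoselectivity, together with the sense and level of the choice between the methylenes, is the unproven part.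

Step 6
Reactants: 10 (3S,4S)-3-{4-[(tert-butyldimethylsilyl)oxy]-3-methoxybenzoyl}-4-(hydroxymethyl)oxolan-2-one
Product: 11 (3S,4R)-4-(bromomethyl)-3-{4-[(tert-butyldimethylsilyl)oxy]-3-methoxybenzoyl}oxolan-2-one
Conditions: CBr4, PPh3, CH2Cl2, 0 °C; 10 used directly after step 5
Reagents that add atoms: tetrabromomethane, BrC(Br)(Br)Br
Why: Appel bromination, in which bromide displaces the alkoxyphosphonium group at the exocyclic CH2 so that no bond at C4 is touched; the base-free medium is chosen so that the acidic C3–H does not close a cyclopropane onto the new C–Br bond.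

Step 7
Reactants: 11 (3S,4R)-4-(bromomethyl)-3-{4-[(tert-butyldimethylsilyl)oxy]-3-methoxybenzoyl}oxolan-2-one, 12 4-bromoveratrole (4-bromo-1,2-dimethoxybenzene)
Product: 13 (3S,4R)-3-{4-[(tert-butyldimethylsilyl)oxy]-3-methoxybenzoyl}-4-(3,4-dimethoxybenzyl)oxolan-2-one
Conditions: NiBr2·glyme (10 mol%), 4,4'-di-tert-butyl-2,2'-bipyridine (10 mol%), NaI (0.5 equiv), Zn powder (2 equiv), 12 (1.5 equiv), DMA, 60 °C
Reagents that add atoms: none
Why: Nickel-catalysed reductive cross-electrophile coupling of an aryl bromide with a primary alkyl bromide, in which the bipyridine nickel catalyst adds to 12, captures the primary radical formed from 11 and reductively eliminates the benzylic CH2–ring B bond; the conditions are neutral and base-free, should tolerate ketone, lactone, silyl ether and acidic C–H, and leave C4 untouched with C3 trans.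

Step 8
Reactants: 13 (3S,4R)-3-{4-[(tert-butyldimethylsilyl)oxy]-3-methoxybenzoyl}-4-(3,4-dimethoxybenzyl)oxolan-2-one
Product: 14 (3S,4R)-4-(3,4-dimethoxybenzyl)-3-(4-hydroxy-3-methoxybenzoyl)oxolan-2-one (target)
Conditions: Bu4NF (1.1 equiv), AcOH (1.5 equiv), THF, 0 °C
Reagents that add atoms: none
Why: Fluoride-induced cleavage of the aryl silyl ether; buffering with acetic acid keeps the medium from opening the lactone, and C3, though acidic, should return to the favoured trans arrangement.

**Compound list**

1 | methyl vanillate (methyl 4-hydroxy-3-methoxybenzoate) | COC(=O)c1ccc(O)c(OC)c1 | starting material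
2 | methyl 4-[(tert-butyldimethylsilyl)oxy]-3-methoxybenzoate | COC(=O)c1ccc(O[Si](C)(C)C(C)(C)C)c(OC)c1 | intermediate
3 | oxetan-3-one | O=C1COC1 | starting material
4 | tert-butyl (triphenylphosphoranylidene)acetate | CC(C)(C)OC(=O)C=P(c1ccccc1)(c1ccccc1)c1ccccc1 | starting material
5 | tert-butyl 2-(oxetan-3-ylidene)acetate | CC(C)(C)OC(=O)C=C1COC1 | intermediate
6 | tert-butyl 2-(oxetan-3-yl)acetate | CC(C)(C)OC(=O)CC1COC1 | intermediate
7 | lithium enolate of 6 (lithium 1-tert-butoxy-2-(oxetan-3-yl)ethenolate) | [Li+].[O-]C(OC(C)(C)C)=CC1COC1 | intermediate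
8 | tert-butyl 3-{4-[(tert-butyldimethylsilyl)oxy]-3-methoxyphenyl}-2-(oxetan-3-yl)-3-oxopropanoate (racemic, C2 labile) | CC(C)(C)OC(=O)C(C1COC1)C(=O)c1ccc(O[Si](C)(C)C(C)(C)C)c(OC)c1 | intermediate
9 | (4S)-2-tert-butoxy-3-{4-[(tert-butyldimethylsilyl)oxy]-3-methoxybenzoyl}-4-(hydroxymethyl)-4,5-dihydro-3H-furan-1-ium (lactonium ion, paired with the chiral phosphate) | COc1cc(C(=O)C2C(OC(C)(C)C)=[O+]C[C@@H]2CO)ccc1O[Si](C)(C)C(C)(C)C | intermediate
10 | (3S,4S)-3-{4-[(tert-butyldimethylsilyl)oxy]-3-methoxybenzoyl}-4-(hydroxymethyl)oxolan-2-one | COc1cc(C(=O)[C@H]2C(=O)OC[C@@H]2CO)ccc1O[Si](C)(C)C(C)(C)C | intermediate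
11 | (3S,4R)-4-(bromomethyl)-3-{4-[(tert-butyldimethylsilyl)oxy]-3-methoxybenzoyl}oxolan-2-one | COc1cc(C(=O)[C@H]2C(=O)OC[C@@H]2CBr)ccc1O[Si](C)(C)C(C)(C)C | intermediate
12 | 4-bromoveratrole (4-bromo-1,2-dimethoxybenzene) | COc1ccc(Br)cc1OC | starting material
13 | (3S,4R)-3-{4-[(tert-butyldimethylsilyl)oxy]-3-methoxybenzoyl}-4-(3,4-dimethoxybenzyl)oxolan-2-one | COc1cc(C(=O)[C@H]2C(=O)OC[C@@H]2Cc2ccc(OC)c(OC)c2)ccc1O[Si](C)(C)C(C)(C)C | intermediate
14 | (3S,4R)-4-(3,4-dimethoxybenzyl)-3-(4-hydroxy-3-methoxybenzoyl)oxolan-2-one | COc1cc(C(=O)[C@H]2C(=O)OC[C@@H]2Cc2ccc(OC)c(OC)c2)ccc1O | target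

**Step count**

Total: 8 steps. Longest linear sequence: 7 steps (3 → 5 → 6 → 8 → 10 → 11 → 13 → 14).

**Steps most likely to fail**

Step 5 (proposed new method). What may go wrong:
- opening of the oxetane by the ketone oxygen or its enol instead of the ester oxygen;
- weak discrimination between the two methylenes;
- acid-induced loss of isobutene before ring opening, followed by decarboxylation;
- migration of the lactone acyl group between the two arms of the product, which would racemise C4;
- ring closure of the new hydroxyl onto the ketone.

Fallback, known chemistry throughout, with C4 taken from the chiral pool. It sets out from 12, which is converted with Mg in THF into (3,4-dimethoxyphenyl)magnesium bromide F1. With catalytic CuI at −30 °C, F1 opens ethyl (1S,5R)-2-oxo-3-oxabicyclo[3.1.0]hexane-1-carboxylate F2 (one step from diethyl malonate and (R)-epichlorohydrin with NaOEt in EtOH) at the cyclopropane CH2 by homoconjugate addition. This should give ethyl (3S,4R)-4-(3,4-dimethoxybenzyl)-2-oxooxolane-3-carboxylate F3. Krapcho decarboxylation (LiCl, wet DMSO, 140 °C) then gives (4R)-4-(3,4-dimethoxybenzyl)oxolan-2-one F4. F4 is deprotonated with LiN(SiMe3)2 (2.2 equiv, THF, −78 °C) and acylated with ester 2 in a Claisen condensation; protonation places the aroyl group trans. The fallback comes back to the route at 13, and step 8 follows unchanged.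

Step 7. What may go wrong:
- quenching of the alkyl radical or alkylnickel species by the acidic C3–H, leading to plain reduction;
- intramolecular displacement of bromide by C3 closing a cyclopropane (this also threatens step 6 and any storage of 11);
- homocoupling of either bromide;
- slow oxidative addition of the electron-rich aryl bromide.

Fallback: the ring closure is made the route. It sets out from 10, which is sulfonylated (MsCl, Et3N, CH2Cl2, 0 °C) to (3S,4R)-3-{4-[(tert-butyldimethylsilyl)oxy]-3-methoxybenzoyl}-4-[(methanesulfonyloxy)methyl]oxolan-2-one F5. DBU then closes, by 3-exo-tet C-alkylation, (1S,5R)-1-{4-[(tert-butyldimethylsilyl)oxy]-3-methoxybenzoyl}-3-oxabicyclo[3.1.0]hexan-2-one F6. The Grignard reagent F1 (from 12), with CuBr·SMe2 (20 mol%) in THF at −40 °C, opens this doubly activated cyclopropane at its CH2 by homoconjugate addition, and the enolate is protonated to the trans lactone. The fallback comes back at 13; the C4 centre (C5 of F6) is never touched.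

Step 4. What may go wrong:
- slow addition of the β-branched enolate to the electron-rich ester;
- cleavage of the aryl silyl ether by the lithium methoxide that is released;
- self-condensation of 6.

Fallback: the order of bond formation is reversed. It sets out from 2, which undergoes Claisen condensation with tert-butyl acetate (LiN(SiMe3)2, THF, −78 °C) to give tert-butyl 3-{4-[(tert-butyldimethylsilyl)oxy]-3-methoxyphenyl}-3-oxopropanoate F7. Knoevenagel condensation with oxetan-3-one 3 (piperidine, AcOH, toluene, 4 Å molecular sieves) gives tert-butyl 3-{4-[(tert-butyldimethylsilyl)oxy]-3-methoxyphenyl}-2-(oxetan-3-ylidene)-3-oxopropanoate F8. Conjugate reduction with the Hantzsch ester (diethyl 2,6-dimethyl-1,4-dihydropyridine-3,5-dicarboxylate) returns to the route at 8.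

Further compounds
F1 | step 5 | (3,4-dimethoxyphenyl)magnesium bromide | COc1ccc([Mg]Br)cc1OC
F2 | step 5 | ethyl (1S,5R)-2-oxo-3-oxabicyclo[3.1.0]hexane-1-carboxylate | O=C1OC[C@@H]2C[C@]12C(=O)OCC
F3 | step 5 | ethyl (3S,4R)-4-(3,4-dimethoxybenzyl)-2-oxooxolane-3-carboxylate | CCOC(=O)[C@H]1C(=O)OC[C@@H]1Cc1ccc(OC)c(OC)c1
F4 | step 5 | (4R)-4-(3,4-dimethoxybenzyl)oxolan-2-one | O=C1OC[C@@H](C1)Cc1ccc(OC)c(OC)c1
F5 | step 7 | (3S,4R)-3-{4-[(tert-butyldimethylsilyl)oxy]-3-methoxybenzoyl}-4-[(methanesulfonyloxy)methyl]oxolan-2-one | COc1cc(C(=O)[C@H]2C(=O)OC[C@@H]2COS(C)(=O)=O)ccc1O[Si](C)(C)C(C)(C)C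
F6 | step 7 | (1S,5R)-1-{4-[(tert-butyldimethylsilyl)oxy]-3-methoxybenzoyl}-3-oxabicyclo[3.1.0]hexan-2-one | O=C1OC[C@@H]2C[C@]12C(=O)c1ccc(O[Si](C)(C)C(C)(C)C)c(OC)c1
F7 | step 4 | tert-butyl 3-{4-[(tert-butyldimethylsilyl)oxy]-3-methoxyphenyl}-3-oxopropanoate | CC(C)(C)OC(=O)CC(=O)c1ccc(O[Si](C)(C)C(C)(C)C)c(OC)c1
F8 | step 4 | tert-butyl 3-{4-[(tert-butyldimethylsilyl)oxy]-3-methoxyphenyl}-2-(oxetan-3-ylidene)-3-oxopropanoate | CC(C)(C)OC(=O)C(=C1COC1)C(=O)c1ccc(O[Si](C)(C)C(C)(C)C)c(OC)c1
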